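**Plan**

- Target: (+)-catechin-(4α→6)-(+)-catechin-(4α→6)-(−)-epicatechin. Flavan numbering (O1, C2, C3, C4, C4a, C5–C8, C8a) is used in each unit; the units are called upper, middle and lower.
- Retrosynthesis: ring C of the lower unit is cut first at O1–C8a and C4–C4a, giving aryl triflate 14 and cis-oxetane 23. The middle C4–aryl bond and the upper C4–C6 bond are then cut to C4 cations of benzylated (+)-catechin.
- Enabling feature: C6 of the lower unit, the carbon bonded to the middle unit, lies between the C5 and C7 oxygens. Without ring C, ring A is therefore a locally symmetric 2,6-dioxygenated aryl group whose para carbon is C8a and whose two free C–H carbons (C4a and C8) are equivalent, so annulation there can only give the 4→6 isomer; O1–C2–C3–C4 maps onto a 2-aryl-oxetan-3-ol.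
- Forward order: (+)-catechin → C4-activated, bromine-capped electrophiles 5 and 6; 5 + arene 8 → 9; 6 adds at C6 of 9 (C8 blocked) → 10; bromine removal and OTIPS → OTf give 14; oxetane 23 comes from an Evans syn glycolate aldol; a palladium/norbornene annulation of 14 with 23 closes the last ring (24); hydrogenolysis gives the target.
- Stereochemistry: C2/C3 of the upper and middle units come from (+)-catechin. Both C4 centres arise by addition to the C4 cation anti to the 3-benzyloxy group (3,4-trans, 4α). C2/C3 of the lower unit come from the auxiliary-controlled syn aldol, are locked cis in the oxetane and pass through the annulation with no bond to either centre broken.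

Key step: step 15

Remark: C4 of 4, 5 and 6 is drawn 4β (alkoxy group trans to the C2 aryl group); this carbon is ionised in steps 7 and 8, so its configuration has no bearing on the outcome.

**Route**

Step 1
Reactants: 1 (+)-catechin
Product: 2 5,7,3',4'-tetra-O-benzyl-(+)-catechin
Conditions: BnBr (4.4 equiv), K2CO3, DMF, 0 °C → rt
Reagents that add atoms: benzyl bromide, BrCc1ccccc1
Why: Williamson etherification of the four phenols, which K2CO3 deprotonates while the secondary C3 hydroxyl stays free; no stereocentre is touched.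

Step 2
Reactants: 2 5,7,3',4'-tetra-O-benzyl-(+)-catechin
Product: 3 3,5,7,3',4'-penta-O-benzyl-(+)-catechin
Conditions: NaH, BnBr, DMF, 0 °C → rt
Reagents that add atoms: benzyl bromide, BrCc1ccccc1
Why: Williamson etherification of the C3 alkoxide, so that every hydroxyl of the upper and middle units carries the same hydrogenolysable group and none can interfere in steps 9, 10 and 15.

Step 3
Reactants: 3 3,5,7,3',4'-penta-O-benzyl-(+)-catechin
Product: 4 4β-(2-ethoxyethoxy)-3,5,7,3',4'-penta-O-benzyl-(+)-catechin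
Conditions: DDQ (2 equiv), 2-ethoxyethanol (5 equiv), CH2Cl2, rt
Reagents that add atoms: 2-ethoxyethanol, CCOCCO
Why: oxidative benzylic etherification: DDQ abstracts hydride from the C4 methylene, which is ortho/para to the ring A oxygens, and the alcohol traps the cation on the face opposite the C2 aryl group.

Step 4
Reactants: 4 4β-(2-ethoxyethoxy)-3,5,7,3',4'-penta-O-benzyl-(+)-catechin
Product: 5 8-bromo-4β-(2-ethoxyethoxy)-3,5,7,3',4'-penta-O-benzyl-(+)-catechin
Conditions: NBS (1.05 equiv), CH2Cl2, −78 → −20 °C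
Reagents that add atoms: N-bromosuccinimide, O=C1CCC(=O)N1Br
Why: electrophilic aromatic bromination; C8 is the more accessible of the two free ring A carbons, and one equivalent of NBS at low temperature should stop at the monobromide that later blocks C8.

Step 5
Reactants: 4 4β-(2-ethoxyethoxy)-3,5,7,3',4'-penta-O-benzyl-(+)-catechin
Product: 6 6,8-dibromo-4β-(2-ethoxyethoxy)-3,5,7,3',4'-penta-O-benzyl-(+)-catechin
Conditions: NBS (2.2 equiv), CH2Cl2, 0 °C → rt
Reagents that add atoms: N-bromosuccinimide, O=C1CCC(=O)N1Br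
Why: exhaustive electrophilic aromatic bromination of C6 and C8 gives an upper-unit electrophile with no nucleophilic ring A carbon, so it cannot self-condense in step 8.

Step 6
Reactants: 7 3,5-bis(benzyloxy)phenol
Product: 8 [3,5-bis(benzyloxy)phenoxy]triisopropylsilane
Conditions: TIPSCl, imidazole, DMF, rt
Reagents that add atoms: chlorotriisopropylsilane, CC(C)[Si](Cl)(C(C)C)C(C)C
Why: silylation of the phenol; the bulky silyl ether marks the oxygen that later becomes the leaving group and shields both flanking ring carbons.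

Step 7
Reactants: 5 8-bromo-4β-(2-ethoxyethoxy)-3,5,7,3',4'-penta-O-benzyl-(+)-catechin; 8 [3,5-bis(benzyloxy)phenoxy]triisopropylsilane
Product: 9 8-bromo-penta-O-benzylcatechin bearing a 4α-[2,6-bis(benzyloxy)-4-(triisopropylsilyloxy)phenyl] group (3,4-trans)
Conditions: TMSOTf (0.3 equiv), 8 (3 equiv), CH2Cl2, −78 → −40 °C; Et3N quench
Reagents that add atoms: none
Why: Friedel–Crafts alkylation: TMSOTf ionises the C4 ether to the ring-A-stabilised benzylic cation, which the arene should attack through its carbon para to the silyl ether (the other two free carbons are shielded by the TIPS group) and anti to the 3-benzyloxy group, setting the 3,4-trans (4α) centre, while the C8 bromine and the excess of 8 suppress self-condensation.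

Step 8
Reactants: 9 8-bromo-penta-O-benzylcatechin bearing a 4α-[2,6-bis(benzyloxy)-4-(triisopropylsilyloxy)phenyl] group; 6 6,8-dibromo-4β-(2-ethoxyethoxy)-3,5,7,3',4'-penta-O-benzyl-(+)-catechin
Product: 10 6,8-dibromo-penta-O-benzylcatechin-(4α→6)-[8-bromo-penta-O-benzylcatechin] bearing the 4α-[2,6-bis(benzyloxy)-4-(triisopropylsilyloxy)phenyl] group on the middle unit
Conditions: TMSOTf (0.5 equiv), 6 (1.5 equiv), CH2Cl2, −40 → 0 °C; Et3N quench
Reagents that add atoms: none
Why: second Friedel–Crafts alkylation by a C4 cation: C6 is the only free ring A carbon of the middle unit (C8 carries bromine), the free carbons of the lower aryl ring are shielded by the adjacent TIPS ether and the dibrominated electrophile cannot oligomerise, so the 4→6 bond should form, again anti to the 3-benzyloxy group (3,4-trans, 4α).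

Step 9
Reactants: 10 tribromide from step 8
Product: 12 penta-O-benzylcatechin-(4α→6)-penta-O-benzylcatechin bearing the 4α-[2,6-bis(benzyloxy)-4-(triisopropylsilyloxy)phenyl] group on the middle unit, via tris-aryllithium 11 (not isolated)
Conditions: n-BuLi (4 equiv), THF, −78 °C; then MeOH, −78 °C → rt
Reagents that add atoms: none
Why: halogen–metal exchange and protonolysis: bromine–lithium exchange at −78 °C is faster than deprotonation of any benzyl ether, and methanol replaces each lithium by hydrogen, so that no aryl halide competes in step 15.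

Step 10
Reactants: 12 debrominated silyl ether from step 9
Product: 14 aryl triflate (12 with OSO2CF3 in place of the silyloxy group), via tetrabutylammonium phenoxide 13 (not isolated)
Conditions: TBAF (1.2 equiv), THF, 0 °C; then PhNTf2 (1.5 equiv), rt
Reagents that add atoms: N-phenylbis(trifluoromethanesulfonimide), O=S(=O)(N(c1ccccc1)S(=O)(=O)C(F)(F)F)C(F)(F)F
Why: fluoride cleaves the aryl silyl ether and the free phenoxide, the only unprotected oxygen in the molecule, is sulfonylated by PhNTf2 (phenol triflation).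

Step 11
Reactants: 15 (S)-4-benzyl-1,3-oxazolidin-2-one; 16 benzyloxyacetyl chloride
Product: 17 (S)-4-benzyl-3-[2-(benzyloxy)acetyl]-1,3-oxazolidin-2-one
Conditions: Et3N, DMAP (cat.), CH2Cl2, 0 °C → rt
Reagents that add atoms: none
Why: N-acylation of the oxazolidinone by the acid chloride under DMAP catalysis.

Step 12
Reactants: 17 (S)-4-benzyl-3-[2-(benzyloxy)acetyl]-1,3-oxazolidin-2-one; 18 3,4-bis(benzyloxy)benzaldehyde
Product: 20 (S)-4-benzyl-3-[(2S,3R)-2-(benzyloxy)-3-[3,4-bis(benzyloxy)phenyl]-3-hydroxypropanoyl]-1,3-oxazolidin-2-one, via dibutylboron Z-enolate 19 (not isolated)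
Conditions: Bu2BOTf (1.1 equiv), Et3N (1.3 equiv), CH2Cl2, −78 → 0 °C; then 18, −78 → 0 °C; H2O2, MeOH, pH 7 buffer
Reagents that add atoms: none
Why: Evans syn aldol reaction: the Z-boron enolate reacts through a Zimmerman–Traxler chair on the enolate face away from the benzyl group of the auxiliary, which should set the (2S,3R) syn pair that becomes C3 and C2 of the lower unit.

Step 13
Reactants: 20 syn aldol adduct
Product: 21 (1R,2R)-2-(benzyloxy)-1-[3,4-bis(benzyloxy)phenyl]propane-1,3-diol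
Conditions: LiBH4, MeOH (1 equiv), THF, 0 °C
Reagents that add atoms: none
Why: reductive cleavage of the N-acyl oxazolidinone by LiBH4 gives the primary alcohol and returns the auxiliary; neither stereocentre is affected.

Step 14
Reactants: 21 (1R,2R)-2-(benzyloxy)-1-[3,4-bis(benzyloxy)phenyl]propane-1,3-diol
Product: 23 (2R,3R)-3-(benzyloxy)-2-[3,4-bis(benzyloxy)phenyl]oxetane (cis), via primary monotosylate 22 (not isolated)
Conditions: n-BuLi (1.0 equiv), THF, 0 °C; TsCl (1.0 equiv), 0 °C; then n-BuLi (1.1 equiv), 0 → 60 °C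
Reagents that add atoms: none
Why: the primary alkoxide is sulfonylated selectively and the benzylic alkoxide then displaces the tosylate in an intramolecular Williamson etherification (4-exo-tet); no bond to either stereocentre is broken, so the syn diol gives the cis-2,3-disubstituted oxetane.

Step 15
Reactants: 14 aryl triflate from step 10; 23 (2R,3R)-3-(benzyloxy)-2-[3,4-bis(benzyloxy)phenyl]oxetane
Product: 24 pentadeca-O-benzyl catechin-(4α→6)-catechin-(4α→6)-epicatechin
Conditions: Pd(OAc)2 (10 mol %), XPhos (20 mol %), 1-methylbicyclo[2.2.1]hept-2-ene (1 equiv), K2CO3 (2.5 equiv), KO2CCMe3 (0.3 equiv), 23 (1.5 equiv), 1,4-dioxane, 100 °C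
Reagents that add atoms: none
Why: Proposed new method: zerovalent palladium should insert into the unhindered C8a–OTf bond of 14, norbornene carbopalladation and carbonate/pivalate-assisted palladation of the adjacent C–H (the future C4a) should give an aryl–norbornyl palladacycle of divalent palladium, and this electron-rich metallacycle should open oxetane 23 by SN2-type oxidative addition at its unsubstituted CH2 (release of about 25 kcal/mol of ring strain) to a tetravalent alkylpalladium alkoxide; C4a–C4 reductive elimination, norbornene extrusion by β-carbon elimination and C8a–O1 reductive elimination then deliver 24 and zerovalent palladium. The closest known reaction type is the Catellani-type palladium/norbornene annulation of aryl iodides with epoxides or aziridines (ortho C–H alkylation by the strained ring, ipso termination by the liberated heteroatom), which gives 2,3-dihydrobenzofurans and indolines; the four-membered ether is used here as the homologous partner to reach the six-membered ring. Ring C of the lower unit is closed in the last event by C(aryl)–O reductive elimination from a seven-membered oxapalladacycle, overall a formal insertion of C4a–C8a into the O1–C4 bond of the oxetane (four- to six-membered ring expansion). No stereocentre is created: C2 and C3 arrive in the cis-oxetane and no bond to either is broken, so the 2R,3R (2,3-cis) arrangement is transferred unchanged. The step needs (a) opening at CH2 and not at the benzylic oxetane carbon, secured by the steric demand of the SN2-type attack under base with no Lewis acid to ionise the benzylic C–O bond, (b) a single annulation, secured because the two C–H bonds flanking the triflate are equivalent by the local symmetry of the 2,6-bis(benzyloxy)aryl ring (either gives the 4→6 isomer), the bridgehead-substituted norbornene leaves after one ortho-alkylation and the tethered alkoxide terminates intramolecularly, and (c) one reactive aryl electrophile only, secured by the removal of the three bromines in step 9.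

Step 16
Reactants: 24 pentadeca-O-benzyl catechin-(4α→6)-catechin-(4α→6)-epicatechin
Product: 25 catechin-(4α→6)-catechin-(4α→6)-epicatechin (CNP0163146.3)
Conditions: H2 (1 atm), Pd(OH)2/C, THF/MeOH/H2O, rt
Reagents that add atoms: none
Why: hydrogenolysis of the fifteen benzyl ethers over Pd(OH)2/C under neutral conditions should leave the acid-sensitive interflavan bonds and all eight stereocentres intact.

**Compound list**

1 | (+)-catechin, (2R,3S)-2-(3,4-dihydroxyphenyl)chromane-3,5,7-triol | Oc1cc(O)c2c(c1)O[C@H](c1ccc(O)c(O)c1)[C@@H](O)C2 | starting material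
2 | 5,7,3',4'-tetra-O-benzyl-(+)-catechin | O(Cc4ccccc4)c1cc(OCc4ccccc4)c2c(c1)O[C@H](c3ccc(OCc4ccccc4)c(OCc4ccccc4)c3)[C@@H](O)C2 | intermediate
3 | 3,5,7,3',4'-penta-O-benzyl-(+)-catechin | O(Cc4ccccc4)c1cc(OCc4ccccc4)c2c(c1)O[C@H](c3ccc(OCc4ccccc4)c(OCc4ccccc4)c3)[C@@H](OCc4ccccc4)C2 | intermediate
4 | 4β-(2-ethoxyethoxy)-3,5,7,3',4'-penta-O-benzyl-(+)-catechin (2,3-trans, alkoxy group trans to the C2 aryl group) | O(Cc4ccccc4)c1cc(OCc4ccccc4)c2c(c1)O[C@H](c3ccc(OCc4ccccc4)c(OCc4ccccc4)c3)[C@@H](OCc4ccccc4)[C@H]2OCCOCC | intermediate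
5 | 8-bromo-4β-(2-ethoxyethoxy)-3,5,7,3',4'-penta-O-benzyl-(+)-catechin | O(Cc4ccccc4)c1cc(OCc4ccccc4)c2c(c1Br)O[C@H](c3ccc(OCc4ccccc4)c(OCc4ccccc4)c3)[C@@H](OCc4ccccc4)[C@H]2OCCOCC | intermediate
6 | 6,8-dibromo-4β-(2-ethoxyethoxy)-3,5,7,3',4'-penta-O-benzyl-(+)-catechin | O(Cc4ccccc4)c1c(Br)c(OCc4ccccc4)c2c(c1Br)O[C@H](c3ccc(OCc4ccccc4)c(OCc4ccccc4)c3)[C@@H](OCc4ccccc4)[C@H]2OCCOCC | intermediate
7 | 3,5-bis(benzyloxy)phenol | Oc1cc(OCc2ccccc2)cc(OCc2ccccc2)c1 | starting material
8 | [3,5-bis(benzyloxy)phenoxy]triisopropylsilane | CC(C)[Si](C(C)C)(C(C)C)Oc1cc(OCc2ccccc2)cc(OCc2ccccc2)c1 | intermediate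
9 | 8-bromo-penta-O-benzylcatechin bearing a 4α-[2,6-bis(benzyloxy)-4-(triisopropylsilyloxy)phenyl] group (2,3-trans, 3,4-trans) | O(Cc4ccccc4)c1cc(OCc4ccccc4)c2c(c1Br)O[C@H](c3ccc(OCc4ccccc4)c(OCc4ccccc4)c3)[C@@H](OCc4ccccc4)[C@@H]2c5c(OCc4ccccc4)cc(O[Si](C(C)C)(C(C)C)C(C)C)cc5OCc4ccccc4 | intermediate
10 | 6,8-dibromo-penta-O-benzylcatechin-(4α→6)-[8-bromo-penta-O-benzylcatechin] bearing the 4α-[2,6-bis(benzyloxy)-4-(triisopropylsilyloxy)phenyl] group on the middle unit | O(Cc4ccccc4)c1c(Br)c(OCc4ccccc4)c2c(c1Br)O[C@H](c3ccc(OCc4ccccc4)c(OCc4ccccc4)c3)[C@@H](OCc4ccccc4)[C@@H]2c5c(OCc4ccccc4)c(Br)c6c(c5OCc4ccccc4)[C@@H](c7c(OCc4ccccc4)cc(O[Si](C(C)C)(C(C)C)C(C)C)cc7OCc4ccccc4)[C@H](OCc4ccccc4)[C@@H](c8ccc(OCc4ccccc4)c(OCc4ccccc4)c8)O6 | intermediate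
11 | tris-aryllithium from 10 (lithium in place of each of the three bromines) | O(Cc4ccccc4)c1c([Li])c(OCc4ccccc4)c2c(c1[Li])O[C@H](c3ccc(OCc4ccccc4)c(OCc4ccccc4)c3)[C@@H](OCc4ccccc4)[C@@H]2c5c(OCc4ccccc4)c([Li])c6c(c5OCc4ccccc4)[C@@H](c7c(OCc4ccccc4)cc(O[Si](C(C)C)(C(C)C)C(C)C)cc7OCc4ccccc4)[C@H](OCc4ccccc4)[C@@H](c8ccc(OCc4ccccc4)c(OCc4ccccc4)c8)O6 | intermediate
12 | penta-O-benzylcatechin-(4α→6)-penta-O-benzylcatechin bearing the 4α-[2,6-bis(benzyloxy)-4-(triisopropylsilyloxy)phenyl] group on the middle unit | O(Cc4ccccc4)c1cc(OCc4ccccc4)c2c(c1)O[C@H](c3ccc(OCc4ccccc4)c(OCc4ccccc4)c3)[C@@H](OCc4ccccc4)[C@@H]2c5c(OCc4ccccc4)cc6c(c5OCc4ccccc4)[C@@H](c7c(OCc4ccccc4)cc(O[Si](C(C)C)(C(C)C)C(C)C)cc7OCc4ccccc4)[C@H](OCc4ccccc4)[C@@H](c8ccc(OCc4ccccc4)c(OCc4ccccc4)c8)O6 | intermediate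
13 | tetrabutylammonium phenoxide of 12 (silyl group removed) | O(Cc4ccccc4)c1cc(OCc4ccccc4)c2c(c1)O[C@H](c3ccc(OCc4ccccc4)c(OCc4ccccc4)c3)[C@@H](OCc4ccccc4)[C@@H]2c5c(OCc4ccccc4)cc6c(c5OCc4ccccc4)[C@@H](c7c(OCc4ccccc4)cc([O-])cc7OCc4ccccc4)[C@H](OCc4ccccc4)[C@@H](c8ccc(OCc4ccccc4)c(OCc4ccccc4)c8)O6.CCCC[N+](CCCC)(CCCC)CCCC | intermediate
14 | aryl triflate: penta-O-benzylcatechin-(4α→6)-penta-O-benzylcatechin bearing a 4α-[2,6-bis(benzyloxy)-4-(trifluoromethanesulfonyloxy)phenyl] group on the middle unit | O(Cc4ccccc4)c1cc(OCc4ccccc4)c2c(c1)O[C@H](c3ccc(OCc4ccccc4)c(OCc4ccccc4)c3)[C@@H](OCc4ccccc4)[C@@H]2c5c(OCc4ccccc4)cc6c(c5OCc4ccccc4)[C@@H](c7c(OCc4ccccc4)cc(OS(=O)(=O)C(F)(F)F)cc7OCc4ccccc4)[C@H](OCc4ccccc4)[C@@H](c8ccc(OCc4ccccc4)c(OCc4ccccc4)c8)O6 | intermediate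
15 | (S)-4-benzyl-1,3-oxazolidin-2-one | O=C1N[C@@H](Cc2ccccc2)CO1 | starting material
16 | benzyloxyacetyl chloride | O=C(Cl)COCc1ccccc1 | starting material
17 | (S)-4-benzyl-3-[2-(benzyloxy)acetyl]-1,3-oxazolidin-2-one | O=C(COCc1ccccc1)N1[C@@H](Cc2ccccc2)COC1=O | intermediate
18 | 3,4-bis(benzyloxy)benzaldehyde | O=Cc1ccc(OCc2ccccc2)c(OCc2ccccc2)c1 | starting material
19 | dibutylboron Z-enolate of 17 | CCCCB(CCCC)O/C(=C\OCc1ccccc1)N1[C@@H](Cc2ccccc2)COC1=O | intermediate
20 | (S)-4-benzyl-3-[(2S,3R)-2-(benzyloxy)-3-[3,4-bis(benzyloxy)phenyl]-3-hydroxypropanoyl]-1,3-oxazolidin-2-one (syn aldol) | O=C([C@@H](OCc1ccccc1)[C@@H](c1ccc(OCc2ccccc2)c(OCc2ccccc2)c1)O)N1[C@@H](Cc2ccccc2)COC1=O | intermediate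
21 | (1R,2R)-2-(benzyloxy)-1-[3,4-bis(benzyloxy)phenyl]propane-1,3-diol | OC[C@@H](OCc1ccccc1)[C@@H](c1ccc(OCc2ccccc2)c(OCc2ccccc2)c1)O | intermediate
22 | (2R,3R)-2-(benzyloxy)-3-[3,4-bis(benzyloxy)phenyl]-3-hydroxypropyl 4-methylbenzenesulfonate | Cc1ccc(cc1)S(=O)(=O)OC[C@@H](OCc1ccccc1)[C@@H](c1ccc(OCc2ccccc2)c(OCc2ccccc2)c1)O | intermediate
23 | (2R,3R)-3-(benzyloxy)-2-[3,4-bis(benzyloxy)phenyl]oxetane (cis) | C1[C@@H](OCc2ccccc2)[C@@H](c2ccc(OCc3ccccc3)c(OCc3ccccc3)c2)O1 | intermediate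
24 | pentadeca-O-benzyl catechin-(4α→6)-catechin-(4α→6)-epicatechin | O(Cc4ccccc4)c1cc(OCc4ccccc4)c2c(c1)O[C@H](c3ccc(OCc4ccccc4)c(OCc4ccccc4)c3)[C@@H](OCc4ccccc4)[C@@H]2c5c(OCc4ccccc4)cc6c(c5OCc4ccccc4)[C@@H](c7c(OCc4ccccc4)cc9c(c7OCc4ccccc4)C[C@@H](OCc4ccccc4)[C@@H](c8ccc(OCc4ccccc4)c(OCc4ccccc4)c8)O9)[C@H](OCc4ccccc4)[C@@H](c8ccc(OCc4ccccc4)c(OCc4ccccc4)c8)O6 | intermediate
25 | catechin-(4α→6)-catechin-(4α→6)-epicatechin (CNP0163146.3) | Oc1cc(O)c2c(c1)O[C@H](c1ccc(O)c(O)c1)[C@@H](O)[C@@H]2c1c(O)cc2c(c1O)[C@@H](c1c(O)cc3c(c1O)C[C@@H](O)[C@@H](c1ccc(O)c(O)c1)O3)[C@H](O)[C@@H](c1ccc(O)c(O)c1)O2 | target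

**Step count and risks**

Total: 16 steps. Longest linear sequence: 10 steps (1, 2, 3, 4, 7, 8, 9, 10, 15, 16).

Steps most likely to fail:

1. Step 15 (proposed annulation). What may go wrong: the palladacycle fails to open the unactivated oxetane, a second ortho-alkylation occurs before norbornene leaves, or the aryl triflate is simply reduced. The fallback uses known chemistry only; it sets out from 5 and 6 and comes back to the route at 25. Commercial (−)-epicatechin would be benzylated at its four phenols (BnBr, K2CO3, DMF) to 5,7,3',4'-tetra-O-benzyl-(−)-epicatechin F1, then at O3 (NaH, BnBr) to 3,5,7,3',4'-penta-O-benzyl-(−)-epicatechin F2, and brominated (NBS, CH2Cl2, −78 °C) to 8-bromo-penta-O-benzyl-(−)-epicatechin F3. TMSOTf-promoted Friedel–Crafts coupling of 5 with an excess of F3, whose only free ring A carbon is C6, would give the dibromo (4α→6) dimer F4. A second coupling with 6 at C6 of the catechin unit of F4 would give the tetrabromo trimer F5. Hydrogenolysis (H2, Pd(OH)2/C, Et3N, THF/MeOH) would remove the fifteen benzyl groups and the four bromines to reach 25.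

2. Step 8. What may go wrong: slow or misdirected Friedel–Crafts attack, since the brominated and doubly flanked C6 is a weak nucleophile and the lower aryl ring may compete for the cation. The fallback changes the order of bond formation so that the hindered 4→6 bond is made on a monomer and arene 8 is introduced last; it sets out from 3 (with 6 and 8) and comes back at 10. Compound 3 would be brominated (NBS, CH2Cl2, −78 °C) to 8-bromo-penta-O-benzyl-(+)-catechin F6. TMSOTf coupling of 6 with F6 at C6 would give the tribromo (4α→6) dimer F7. DDQ and 2-ethoxyethanol would oxidise the only remaining C4 methylene to the C4-activated dimer F8, and TMSOTf coupling of F8 with 8 would return to 10.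

3. Step 7. What may go wrong: poor site selectivity on the arene, with attack ortho instead of para to the silyl ether. The fallback removes the question with a threefold-symmetric nucleophile; it sets out from 5 and comes back at 9. Compound 5 would be coupled with a large excess of phloroglucinol (BF3·OEt2, THF/CH2Cl2, 0 °C) to the 4α-(2,4,6-trihydroxyphenyl) adduct F9. The unhindered para hydroxyl would be silylated (TIPSCl, 1 equiv, imidazole, DMF) to the para-silyl ether F10, and the two hindered hydroxyls benzylated (BnBr, K2CO3, acetone) to give 9.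

Further compounds
F1 | step 15 | 5,7,3',4'-tetra-O-benzyl-(−)-epicatechin | O(Cc4ccccc4)c1cc(OCc4ccccc4)c2c(c1)O[C@H](c3ccc(OCc4ccccc4)c(OCc4ccccc4)c3)[C@H](O)C2
F2 | step 15 | 3,5,7,3',4'-penta-O-benzyl-(−)-epicatechin | O(Cc4ccccc4)c1cc(OCc4ccccc4)c2c(c1)O[C@H](c3ccc(OCc4ccccc4)c(OCc4ccccc4)c3)[C@H](OCc4ccccc4)C2
F3 | step 15 | 8-bromo-3,5,7,3',4'-penta-O-benzyl-(−)-epicatechin | O(Cc4ccccc4)c1cc(OCc4ccccc4)c2c(c1Br)O[C@H](c3ccc(OCc4ccccc4)c(OCc4ccccc4)c3)[C@H](OCc4ccccc4)C2
F4 | step 15 | 8-bromo-penta-O-benzylcatechin-(4α→6)-8-bromo-penta-O-benzylepicatechin | O(Cc4ccccc4)c1cc(OCc4ccccc4)c2c(c1Br)O[C@H](c3ccc(OCc4ccccc4)c(OCc4ccccc4)c3)[C@@H](OCc4ccccc4)[C@@H]2c7c(OCc4ccccc4)c(Br)c9c(c7OCc4ccccc4)C[C@@H](OCc4ccccc4)[C@@H](c8ccc(OCc4ccccc4)c(OCc4ccccc4)c8)O9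
F5 | step 15 | 6,8-dibromo-penta-O-benzylcatechin-(4α→6)-8-bromo-penta-O-benzylcatechin-(4α→6)-8-bromo-penta-O-benzylepicatechin | O(Cc4ccccc4)c1c(Br)c(OCc4ccccc4)c2c(c1Br)O[C@H](c3ccc(OCc4ccccc4)c(OCc4ccccc4)c3)[C@@H](OCc4ccccc4)[C@@H]2c5c(OCc4ccccc4)c(Br)c6c(c5OCc4ccccc4)[C@@H](c7c(OCc4ccccc4)c(Br)c9c(c7OCc4ccccc4)C[C@@H](OCc4ccccc4)[C@@H](c8ccc(OCc4ccccc4)c(OCc4ccccc4)c8)O9)[C@H](OCc4ccccc4)[C@@H](c8ccc(OCc4ccccc4)c(OCc4ccccc4)c8)O6
F6 | step 8 | 8-bromo-3,5,7,3',4'-penta-O-benzyl-(+)-catechin | O(Cc4ccccc4)c1cc(OCc4ccccc4)c2c(c1Br)O[C@H](c3ccc(OCc4ccccc4)c(OCc4ccccc4)c3)[C@@H](OCc4ccccc4)C2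
F7 | step 8 | 6,8-dibromo-penta-O-benzylcatechin-(4α→6)-8-bromo-penta-O-benzylcatechin | O(Cc4ccccc4)c1c(Br)c(OCc4ccccc4)c2c(c1Br)O[C@H](c3ccc(OCc4ccccc4)c(OCc4ccccc4)c3)[C@@H](OCc4ccccc4)[C@@H]2c5c(OCc4ccccc4)c(Br)c6c(c5OCc4ccccc4)C[C@H](OCc4ccccc4)[C@@H](c8ccc(OCc4ccccc4)c(OCc4ccccc4)c8)O6
F8 | step 8 | 6,8-dibromo-penta-O-benzylcatechin-(4α→6)-[8-bromo-4β-(2-ethoxyethoxy)-penta-O-benzylcatechin] | O(Cc4ccccc4)c1c(Br)c(OCc4ccccc4)c2c(c1Br)O[C@H](c3ccc(OCc4ccccc4)c(OCc4ccccc4)c3)[C@@H](OCc4ccccc4)[C@@H]2c5c(OCc4ccccc4)c(Br)c6c(c5OCc4ccccc4)[C@H](OCCOCC)[C@H](OCc4ccccc4)[C@@H](c8ccc(OCc4ccccc4)c(OCc4ccccc4)c8)O6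
F9 | step 7 | 8-bromo-penta-O-benzylcatechin bearing a 4α-(2,4,6-trihydroxyphenyl) group | O(Cc4ccccc4)c1cc(OCc4ccccc4)c2c(c1Br)O[C@H](c3ccc(OCc4ccccc4)c(OCc4ccccc4)c3)[C@@H](OCc4ccccc4)[C@@H]2c5c(O)cc(O)cc5O
F10 | step 7 | 8-bromo-penta-O-benzylcatechin bearing a 4α-[2,6-dihydroxy-4-(triisopropylsilyloxy)phenyl] group | O(Cc4ccccc4)c1cc(OCc4ccccc4)c2c(c1Br)O[C@H](c3ccc(OCc4ccccc4)c(OCc4ccccc4)c3)[C@@H](OCc4ccccc4)[C@@H]2c5c(O)cc(O[Si](C(C)C)(C(C)C)C(C)C)cc5O
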